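**The question.** Over 15 d, G and L in this flask pass through X, the intermediate, on the way to D, and I want the crest of cX. This flask holds less Z than Sunday's run.

| flask | G | L | Z | remark | time |
|---|---|---|---|---|---|
| Sunday's | 1.4 M | 1.5 equiv | 0.14 M | run made earlier |  |
| flask | 1.4 M | 1.50 equiv | 0.0700 M |  | 15 d |

Sunday's run (percent of the G charged)

| time / d | X / % | D / % |
|---|---|---|
| 0.250 | 7.6 | 3.9 |
| 0.833 | 9.2 | 19.5 |
| 1.25 | 7.5 | 29.3 |
| 2.00 | 4.9 | 42.4 |
| 3.00 | 2.7 | 52.3 |

(each reading ± 0.5 percentage points)

* when, up to 15 d, the flask holds most X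
* the amount of X, in percent of the G charged, at that time

- no earlier run changes the charge of Z; that part of a forecast is a guess

**The lag.** I treat cX as a first-order lag. On Sunday, D gains 0.235 d⁻¹ of the charge between 0.833 d and 1.25 d, over a mean X of 8.35 %. So I read from these scattered readings that X drains at kX = 2.81 d⁻¹, and 0.246 d is the half-life of X so read, my clock.

**The curve.** On Sunday, cX starts at zero with a slope equal to the supply, the gain of X plus D. The readings give 0.460 d⁻¹ over the first interval and 0.295 d⁻¹ over the next, so I read a supply falling at kS = 1.07 d⁻¹. Extrapolated back to the start, it stands at 0.526 d⁻¹, so the level cX chases begins at 18.7 %. My estimate of Sunday's crest, where cX meets that falling level, is ln(kX/kS)/(kX−kS) = 0.555 d, or 2.26 half-lives, with 10.3 %. The tail of Sunday's readings then halves about every 1.16 d, and 15 d is 12.9 such tails. No earlier run varies Z, so I carry this estimate over to the new flask as a guess.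

**The forecast.** It gives 0.75 d (0.45 d to 1.4 d) and 5.5 % (3.8 % to 9.3 %), on a different guess from mine: “Halving Z then halves formation”.

**The result.** G + L → X (k = 0.0106 L mol⁻¹ h⁻¹); X → D (k = 0.124 h⁻¹); G → E (k = 0.00616 h⁻¹); L + X ⇌ Q (K = 9.40 L mol⁻¹, k = 8.46 × 10⁻⁴ L mol⁻¹ h⁻¹); Z + X → J (k = 0.0768 L mol⁻¹ h⁻¹)

The flask holds most X at 0.561 d, with 10.1 %, which is 2.28 half-lives of X by my clock. In the scheme, the half-life of X by the passing of X into D alone is 0.23 d at 15.0 d, shorter than the 1.3 d half-life of G by the passing of G + L into X alone with the other concentrations as charged, and a flask with half the G and all other amounts as they are crests at 0.590 d, or 2.40 of the same half-lives.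

The data were generated by integration for substances that don't exist; noise was put on by code.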